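The rate constants belong to no real substance; what happens was integrated by code.

I began from a ratio in which time cancels: how fast transfer refills the dissolved gas, over how fast the solution can lose it.

    substrate + dissolved gas → target (k1 = 0.11 L mol⁻¹ s⁻¹)
    substrate ⇌ dormant form (K2 = 0.20, k2 = 1.5 s⁻¹)
    substrate + target → side product (k3 = 0.027 L mol⁻¹ s⁻¹)
    gas phase ⇌ dissolved gas, rate k4*(csat - [dissolved gas]) (k4 = 0.85 s⁻¹, csat = 200 mM)
    dissolved gas + target → over-reaction product (k5 = 0.20 L mol⁻¹ s⁻¹)

substrate 1.5 M; gas phase 200 mM (held); time 8.0 s

- in percentages every species weighs as the substrate in it: one side product counts as two
- at the start none of the gas is dissolved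
- run time (flask): 8.0 s

- how much target there is at 8.0 s, in percent of the substrate charged
- concentration of dissolved gas in solution at 2.0 s, in percent of saturation
- the change that raises the amount of target at 8.0 s, in percent of the substrate charged most ("none" if none brings more than 2 percentage points) (dawn / winter / none)
- amount of target at 8.0 s, in percent of the substrate charged, after winter

- Substrate and dormant form relax with half-life 0.0770 s, far shorter than the 8.0 s of the run, so I took free [substrate] as 1.25 M once that relaxation was over. Its uptake of dissolved gas is then pseudo-first-order, with constant 0.138 s⁻¹.
- I named the supply share 86.1%: the transfer coefficient divided by itself plus that uptake constant, which, setting aside the use of dissolved gas by target, is the plateau of [dissolved gas] as a fraction of saturation. The plateau was 0.172 M, approached with time constant 1.01 s, so at 2.0 s I expected 74.2% of saturation.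
- My first ceiling for target put the plateau at time zero, with no losses and free substrate held at its start: 12.6%. Starting the clock one time constant late gave 0.165 M.
- Losses of target at first order, with constant 0.0682 s⁻¹ taken at those same concentrations, brought my upper figure to 8.77%, an estimate rather than a strict bound.
- For a floor, I charged two substrates against each target of that 0.165 M and scaled that upper figure down, which gave 6.84%.
- Dawn multiplied the plateau by 1.07 and winter by 2, so I chose winter. Its upper figure came to 15.7%.
- The forecast gave 8.2% of target, inside my bracket, with 74% of saturation, winter as best and 13.9% after it, saying “Doubling saturation doubles dissolved gas”.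
- The simulation gave 8.25%, also inside, with 74.0% of saturation and 13.9% after winter. Winter won, adding 5.7 percentage points against 0.95 points for dawn.
- In the neighbour flask, charged with 0.38 M of substrate, the supply share rose to 96.1%, a plateau of 0.192 M. The same upper figure came to 10.3% of its charge. That flask read 0.191 M of dissolved gas at 8.00 s, and target stood at 9.70%, below that figure.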